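**Assumption:** the target SMILES contains no stereocentre and no stereogenic double bond (the chromene alkene is fixed cis by its ring), so the compound is achiral and the route delivers that single compound.

## Retrosynthetic overview

1. Gancaonin H 14 comes from its 7-O-MOM ether 13 by acetal hydrolysis.
2. 13 comes from the ortho-prenylphenol 9 by a one-pot oxygenative cyclization that forms the C5'–O bond and the O4'–CMe2 bond; this builds the dimethylpyran ring, the only ring made in the route.
3. 9 comes from the 6,3'-diallyl compound 7 by double cross-metathesis, and 7 from bis-allyl ether 5 by two aromatic Claisen shifts (O5 to C6, O4' to C3').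
4. 5 comes from genistein 1 by 7-O-MOM protection, then O-allylation; rings A, B and C are bought intact.

## Route

Step 1
Reactants: 1 genistein (5,7-dihydroxy-3-(4-hydroxyphenyl)-4H-chromen-4-one); 2 chloromethyl methyl ether (MOMCl)
Product: 3 5-hydroxy-3-(4-hydroxyphenyl)-7-(methoxymethoxy)-4H-chromen-4-one (7-O-MOM-genistein)
Conditions: KOt-Bu (1.0 equiv), DMF, 0 °C; then MOMCl (1.05 equiv), 0 °C to rt
Reagents that add atoms: chloromethyl methyl ether, COCCl
Why: The 7-OH is the most acidic hydroxyl of genistein (para to the C4 carbonyl, pKa about 7 against about 10 for 4'-OH, with 5-OH chelated), so one equivalent of base gives only the 7-phenoxide and Williamson O-alkylation caps O7.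

Step 2
Reactants: 3 7-O-MOM-genistein; 4 allyl bromide
Product: 5 5-(allyloxy)-3-[4-(allyloxy)phenyl]-7-(methoxymethoxy)-4H-chromen-4-one
Conditions: allyl bromide (3 equiv), K2CO3 (4 equiv), DMF, 60 °C
Reagents that add atoms: allyl bromide, C=CCBr
Why: Williamson etherification in warm DMF alkylates both the free 4'-OH and the chelated, less reactive 5-OH, while the MOM acetal is inert to base.

Step 3
Reactants: 5 5,4'-bis-O-allyl-7-O-MOM-genistein
Product: 7 6-allyl-3-(3-allyl-4-hydroxyphenyl)-5-hydroxy-7-(methoxymethoxy)-4H-chromen-4-one, via 6-C-allyl 4'-O-allyl ether 6 (not isolated)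
Conditions: Eu(fod)3 [europium tris(6,6,7,7,8,8,8-heptafluoro-2,2-dimethyl-3,5-octanedionate)] (10 mol %), 1,2-dichlorobenzene, 90 °C, 12 h; then 180 °C, 6 h
Reagents that add atoms: none
Why: Two aromatic Claisen rearrangements ([3,3]-sigmatropic): the europium Lewis acid binds C4=O/O5 and moves the 5-O-allyl group to C6, the only open ortho position (C4a is blocked), at a temperature where the dienone enolizes before any Cope shift to C8, and further heating moves the 4'-O-allyl group to C3' (both ortho positions of ring B are equivalent).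

Step 4
Reactants: 7 6,3'-diallyl compound; 8 2-methyl-2-butene
Product: 9 5-hydroxy-3-[4-hydroxy-3-(3-methylbut-2-en-1-yl)phenyl]-7-(methoxymethoxy)-6-(3-methylbut-2-en-1-yl)-4H-chromen-4-one (7-O-MOM-lupalbigenin)
Conditions: RuCl2(=CHPh)(PCy3)(H2IMes) (second-generation Grubbs catalyst, 2 × 5 mol %), 2-methyl-2-butene/CH2Cl2 1:1, 40 °C, sealed tube
Reagents that add atoms: 2-methyl-2-butene, CC=C(C)C
Why: Olefin cross-metathesis of both terminal allyl groups with excess 2-methyl-2-butene turns allyl into prenyl with loss of propene, and the ruthenium carbene tolerates free phenols, the chromone and the MOM acetal.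

Step 5
Reactants: 9 7-O-MOM-lupalbigenin; 10 IBX (2-iodoxybenzoic acid)
Product: 13 5-hydroxy-3-(8-hydroxy-2,2-dimethyl-2H-chromen-6-yl)-7-(methoxymethoxy)-6-(3-methylbut-2-en-1-yl)-4H-chromen-4-one (7-O-MOM-gancaonin H), via ortho-quinone 11 (not isolated), via ortho-quinone methide 12 (not isolated)
Conditions: IBX (1.05 equiv), DMF, 0 °C to rt, 1 h; then pyridine (5 equiv), 40 °C, 2 h, argon
Reagents that add atoms: IBX, O=C1OI(=O)(O)c2ccccc12
Why: Proposed new method: one-pot oxygenative cyclization of an ortho-prenylphenol to an 8-hydroxy-2,2-dimethyl-2H-chromene — IBX transfers oxygen to the only free ortho carbon (C5') of the ring B phenol and leaves as 2-iodobenzoic acid (pentavalent iodine ends as monovalent iodine), giving ortho-quinone 11; pyridine then moves a proton from the prenyl CH2, which is vinylogously conjugated to the C5' carbonyl, to give ortho-quinone methide 12, whose oxatriene closes by oxa-6π-electrocyclization through the C4' oxygen, forming the pyran C–O bond and restoring aromaticity; ring A stays out because O7 is capped and the chelated 5-OH has no free ortho position; the closest known reaction types are the IBX ortho-oxygenation of phenols to ortho-quinones and the base-induced isomerization of prenylated para-benzoquinones to 6-chromenols (ubiquinone to ubichromenol), which to my knowledge have not been joined in a tandem on an ortho-quinone.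

Step 6
Reactants: 13 7-O-MOM-gancaonin H
Product: 14 gancaonin H (5,7-dihydroxy-3-(8-hydroxy-2,2-dimethyl-2H-chromen-6-yl)-6-(3-methylbut-2-en-1-yl)-4H-chromen-4-one)
Conditions: 3 M HCl (aq), MeOH, 40 °C, 2 h
Reagents that add atoms: none
Why: Acid-catalysed acetal hydrolysis; the 7-O-MOM group sits on a vinylogous-ester oxygen and should cleave under conditions mild enough to leave the prenyl group, the 2H-chromene and the phenols intact.

## Compound list

1 | genistein | Oc1cc(O)c2c(=O)c(-c3ccc(O)cc3)coc2c1 | starting material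
2 | chloromethyl methyl ether (MOMCl) | COCCl | starting material
3 | 5-hydroxy-3-(4-hydroxyphenyl)-7-(methoxymethoxy)-4H-chromen-4-one | COCOc1cc(O)c2c(=O)c(-c3ccc(O)cc3)coc2c1 | intermediate
4 | allyl bromide | C=CCBr | starting material
5 | 5-(allyloxy)-3-[4-(allyloxy)phenyl]-7-(methoxymethoxy)-4H-chromen-4-one | COCOc1cc(OCC=C)c2c(=O)c(-c3ccc(OCC=C)cc3)coc2c1 | intermediate
6 | 6-allyl-3-[4-(allyloxy)phenyl]-5-hydroxy-7-(methoxymethoxy)-4H-chromen-4-one | COCOc1cc2occ(-c3ccc(OCC=C)cc3)c(=O)c2c(O)c1CC=C | intermediate (not isolated)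
7 | 6-allyl-3-(3-allyl-4-hydroxyphenyl)-5-hydroxy-7-(methoxymethoxy)-4H-chromen-4-one | COCOc1cc2occ(-c3ccc(O)c(CC=C)c3)c(=O)c2c(O)c1CC=C | intermediate
8 | 2-methyl-2-butene | CC=C(C)C | starting material
9 | 7-O-MOM-lupalbigenin | COCOc1cc2occ(-c3ccc(O)c(CC=C(C)C)c3)c(=O)c2c(O)c1CC=C(C)C | intermediate
10 | IBX (1-hydroxy-1,2-benziodoxol-3(1H)-one 1-oxide) | O=C1OI(=O)(O)c2ccccc12 | starting material
11 | ortho-quinone: 5-[5-hydroxy-7-(methoxymethoxy)-6-(3-methylbut-2-en-1-yl)-4-oxo-4H-chromen-3-yl]-3-(3-methylbut-2-en-1-yl)cyclohexa-3,5-diene-1,2-dione | COCOc1cc2occ(C3=CC(=O)C(=O)C(CC=C(C)C)=C3)c(=O)c2c(O)c1CC=C(C)C | intermediate (not isolated)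
12 | ortho-quinone methide: 2-hydroxy-4-[5-hydroxy-7-(methoxymethoxy)-6-(3-methylbut-2-en-1-yl)-4-oxo-4H-chromen-3-yl]-6-(3-methylbut-2-en-1-ylidene)cyclohexa-2,4-dien-1-one, dienyl chain cis to the ring carbonyl | COCOc1cc2occ(C3=CC(=C/C=C(C)C)/C(=O)C(O)=C3)c(=O)c2c(O)c1CC=C(C)C | intermediate (not isolated)
13 | 7-O-MOM-gancaonin H | COCOc1cc2occ(-c3cc(O)c4c(c3)C=CC(C)(C)O4)c(=O)c2c(O)c1CC=C(C)C | intermediate
14 | gancaonin H | CC(C)=CCc1c(O)cc2occ(-c3cc(O)c4c(c3)C=CC(C)(C)O4)c(=O)c2c1O | target

## Step count and risks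

Total step count: 6. Longest linear sequence: 6 steps (from genistein 1).

**Step 5 (proposed new step).** Risks are over-oxidation of the product phenol by residual IBX, side reactions of ortho-quinone 11 (dimerization, addition of nucleophiles) and slow tautomerization. The fallback uses known chemistry, sets out from 9 and comes back at 13. IBX in DMF followed by aqueous Na2S2O4 in the same flask (known phenol-to-catechol sequence) gives the catechol 7-O-MOM-isoangustone A F1. TBSCl (1.05 equiv) and imidazole in DMF at 0 °C silylate the less hindered 3'-OH to give the mono-silyl ether F2. DDQ (1.1 equiv) in benzene at rt closes the pyran ring by the known dehydrogenative cyclization of ortho-prenylphenols, giving the silylated chromene F3; the electron-rich ring B phenol should react before the chelated 5-OH/6-prenyl pair. Bu4NF/AcOH in THF at 0 °C then returns 13.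

**Step 3 (double Claisen).** Risks are partial Claisen–Cope migration to C8, incomplete rearrangement of the ring B ether and loss of MOM at 180 °C. The fallback replaces the sigmatropic approach by halogenation and cross-coupling; it sets out from 3 and comes back at 9, bypassing steps 2 to 4. BnMe3N ICl2 (2.1 equiv) with CaCO3 in CH2Cl2/MeOH at rt iodinates C6 (directed by the free 5-OH) and C3' (ortho to 4'-OH) to give the diiodide F4. Double Stille coupling with tributyl(3-methylbut-2-en-1-yl)stannane, Pd(PPh3)4 and CsF in DMF at 80 °C gives 9.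

**Step 1 (selective mono-protection).** The risk is a mixture of 7-O-, 4'-O- and bis-MOM ethers. The fallback replaces direct alkylation by acylation and regioselective deacylation; it sets out from 1 and comes back at 3. Ac2O/pyridine at rt gives 7,4'-di-O-acetylgenistein F5 (the chelated 5-OH stays free). PhSH and imidazole in N-methylpyrrolidone at rt remove only the 7-O-acetyl group, the ester para to the C4 carbonyl, to give 4'-O-acetylgenistein F6. MOMCl and i-Pr2NEt in CH2Cl2 give 4'-O-acetyl-7-O-MOM-genistein F7, and K2CO3 in MeOH at 0 °C returns 3.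

## Further compounds

F1 | step 5 | 7-O-MOM-isoangustone A: 3-[3,4-dihydroxy-5-(3-methylbut-2-en-1-yl)phenyl]-5-hydroxy-7-(methoxymethoxy)-6-(3-methylbut-2-en-1-yl)-4H-chromen-4-one | COCOc1cc2occ(-c3cc(O)c(O)c(CC=C(C)C)c3)c(=O)c2c(O)c1CC=C(C)C
F2 | step 5 | 3-[3-(tert-butyldimethylsilyloxy)-4-hydroxy-5-(3-methylbut-2-en-1-yl)phenyl]-5-hydroxy-7-(methoxymethoxy)-6-(3-methylbut-2-en-1-yl)-4H-chromen-4-one | COCOc1cc2occ(-c3cc(O[Si](C)(C)C(C)(C)C)c(O)c(CC=C(C)C)c3)c(=O)c2c(O)c1CC=C(C)C
F3 | step 5 | 3-[8-(tert-butyldimethylsilyloxy)-2,2-dimethyl-2H-chromen-6-yl]-5-hydroxy-7-(methoxymethoxy)-6-(3-methylbut-2-en-1-yl)-4H-chromen-4-one | COCOc1cc2occ(-c3cc(O[Si](C)(C)C(C)(C)C)c4c(c3)C=CC(C)(C)O4)c(=O)c2c(O)c1CC=C(C)C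
F4 | step 3 | 5-hydroxy-3-(4-hydroxy-3-iodophenyl)-6-iodo-7-(methoxymethoxy)-4H-chromen-4-one | COCOc1cc2occ(-c3ccc(O)c(I)c3)c(=O)c2c(O)c1I
F5 | step 1 | 7,4'-di-O-acetylgenistein | CC(=O)Oc1ccc(-c2coc3cc(OC(C)=O)cc(O)c3c2=O)cc1
F6 | step 1 | 4'-O-acetylgenistein | CC(=O)Oc1ccc(-c2coc3cc(O)cc(O)c3c2=O)cc1
F7 | step 1 | 4'-O-acetyl-7-O-MOM-genistein | COCOc1cc(O)c2c(=O)c(-c3ccc(OC(C)=O)cc3)coc2c1
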